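The middle flavan unit's pyran ring (ring C) is built last. Ring A of that unit, a phloroglucinol already C-linked to the gallocatechin unit, is a 1,3-C,O-bis-nucleophile (phenolic O1 and the ortho carbon C4a). A trans-epoxy benzylic carbinol that carries the ent-catechin unit on C4 and the catechol ring on C2 is the matching 1,3-bis-electrophile. One acid-catalysed operation joins these two advanced fragments: Friedel–Crafts arylation at C4 (C4a–C4) and 6-endo epoxide opening (O1–C2) close ring C and set C2 and C4 around the epoxide-derived C3 carbinol.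

Key step: step 12

Remark on the chemistry: the SMILES is read as gallocatechin-(4α→8)-catechin-(4β→8)-ent-catechin (top unit 2R,3S,4S, 3,4-trans; middle unit 2R,3S,4S, 3,4-cis; bottom unit 2S,3R); (+)-gallocatechin and (−)-catechin are taken as commercial.

Step 1
Reactants: 1 (+)-gallocatechin
Product: 2 5,7,3',4',5'-penta-O-benzyl-(+)-gallocatechin
Conditions: BnBr (5.5 equiv), K2CO3, DMF, 0 °C → rt, argon
Reagents that add atoms: benzyl bromide BrCc1ccccc1
Why: Williamson etherification under carbonate conditions alkylates the five phenols, leaves the less acidic C3 alcohol free and touches no stereocentre.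

Step 2
Reactants: 2 5,7,3',4',5'-penta-O-benzyl-(+)-gallocatechin
Product: 3 4β-(2-ethoxyethoxy)-5,7,3',4',5'-penta-O-benzyl-(+)-gallocatechin
Conditions: DDQ, 2-ethoxyethanol, CH2Cl2, rt
Reagents that add atoms: 2-ethoxyethanol CCOCCO
Why: DDQ benzylic C–H oxidation removes hydride from C4, helped by the 5,7-dibenzyloxy ring, and the cation should be trapped by the alcohol anti to the C2 aryl group (this C4 configuration is erased again in step 4).

Step 3
Reactants: 3 4β-(2-ethoxyethoxy)-5,7,3',4',5'-penta-O-benzyl-(+)-gallocatechin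
Product: 4 3-O-acetyl-4β-(2-ethoxyethoxy)-5,7,3',4',5'-penta-O-benzyl-(+)-gallocatechin
Conditions: Ac2O, DMAP (cat.), pyridine, rt
Reagents that add atoms: acetic anhydride CC(=O)OC(C)=O
Why: DMAP-catalysed acylation of the only free hydroxyl installs the ester that serves as participating group in step 4.

Step 4
Reactants: 4 3-O-acetyl-4β-(2-ethoxyethoxy)-5,7,3',4',5'-penta-O-benzyl-(+)-gallocatechin; 5 3,5-bis(benzyloxy)phenol (3 equiv)
Product: 6 3-O-acetyl-4α-[2,4-bis(benzyloxy)-6-hydroxyphenyl]-5,7,3',4',5'-penta-O-benzyl-(+)-gallocatechin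
Conditions: TMSOTf (cat.), CH2Cl2, −78 → −40 °C
Reagents that add atoms: none
Why: Lewis-acid-promoted Friedel–Crafts arylation of the flavan-4-yl cation, in which the 3-O-acetyl group bridges the β face as an acetoxonium ion so that the phenol, reacting through the less hindered carbon ortho to its free OH, should enter from the α face and give the 3,4-trans (4α) product.

Step 5
Reactants: 7 3,4-bis(benzyloxy)benzaldehyde; 8 triethyl phosphonoacetate
Product: 9 ethyl (E)-3-[3,4-bis(benzyloxy)phenyl]prop-2-enoate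
Conditions: NaH, THF, 0 °C → rt
Reagents that add atoms: none
Why: Horner–Wadsworth–Emmons olefination with a stabilised phosphonate should give the E-cinnamate.

Step 6
Reactants: 9 ethyl (E)-3-[3,4-bis(benzyloxy)phenyl]prop-2-enoate
Product: 10 (E)-3-[3,4-bis(benzyloxy)phenyl]prop-2-en-1-ol
Conditions: iBu2AlH (2.2 equiv), CH2Cl2, −78 → 0 °C
Reagents that add atoms: none
Why: 1,2-reduction of the ester with iBu2AlH gives the allylic alcohol without touching the alkene or the benzyl ethers.

Step 7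
Reactants: 10 (E)-3-[3,4-bis(benzyloxy)phenyl]prop-2-en-1-ol
Product: 11 [(2S,3S)-3-[3,4-bis(benzyloxy)phenyl]oxiran-2-yl]methanol
Conditions: TBHP, Ti(OiPr)4 (10 mol %), L-(+)-diisopropyl tartrate (12 mol %), 4 Å MS, CH2Cl2, −25 °C
Reagents that add atoms: tert-butyl hydroperoxide CC(C)(C)OO
Why: Sharpless asymmetric epoxidation with the L-(+)-tartrate should deliver oxygen to the face that gives the (2S,3S)-epoxide, which fixes C3 and, after inversion in step 12, C2 of the middle unit.

Step 8
Reactants: 11 [(2S,3S)-3-[3,4-bis(benzyloxy)phenyl]oxiran-2-yl]methanol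
Product: 12 (2R,3S)-3-[3,4-bis(benzyloxy)phenyl]oxirane-2-carbaldehyde
Conditions: Dess–Martin periodinane, pyridine, CH2Cl2, 0 °C; used crude
Reagents that add atoms: none
Why: buffered Dess–Martin oxidation converts the primary alcohol into the aldehyde without opening the epoxide or changing its geometry (the 2R label results only from the change in priorities).

Step 9
Reactants: 13 (−)-catechin
Product: 14 3,5,7,3',4'-penta-O-benzyl-(−)-catechin
Conditions: BnBr, K2CO3, DMF, rt; then NaH, 0 °C → rt (same flask)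
Reagents that add atoms: benzyl bromide BrCc1ccccc1
Why: Williamson etherification in two stages, carbonate for the four phenols and NaH for the C3 alcohol, with no change at C2 or C3.

Step 10
Reactants: 14 3,5,7,3',4'-penta-O-benzyl-(−)-catechin
Product: 15 8-bromo-3,5,7,3',4'-penta-O-benzyl-(−)-catechin
Conditions: NBS, CH2Cl2, −78 °C → rt
Reagents that add atoms: N-bromosuccinimide O=C1CCC(=O)N1Br
Why: electrophilic aromatic bromination with NBS, which should be regioselective for C8, the more accessible of the two free positions of ring A.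

Step 11
Reactants: 15 8-bromo-3,5,7,3',4'-penta-O-benzyl-(−)-catechin; 12 (2R,3S)-3-[3,4-bis(benzyloxy)phenyl]oxirane-2-carbaldehyde
Product: 17 (RS)-[3,5,7,3',4'-penta-O-benzyl-(−)-catechin-8-yl]{(2S,3S)-3-[3,4-bis(benzyloxy)phenyl]oxiran-2-yl}methanol, via the 8-lithio flavan 16 (not isolated)
Conditions: n-BuLi (1.0 equiv), THF, −78 °C; then 12, −78 °C; H2O
Reagents that add atoms: none
Why: bromine–lithium exchange gives an aryllithium flanked by two ether oxygens that should add 1,2 to the aldehyde faster than it attacks the epoxide, and the carbinol centre forms as a mixture that does not matter because it is ionised in step 12.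

Step 12
Reactants: 6 3-O-acetyl-4α-[2,4-bis(benzyloxy)-6-hydroxyphenyl]-5,7,3',4',5'-penta-O-benzyl-(+)-gallocatechin (1.3 equiv); 17 epoxy carbinol (both epimers)
Product: 19 3-O-acetyl-penta-O-benzylgallocatechin-(4α→8)-5,7,3',4'-tetra-O-benzylcatechin-(4β→8)-penta-O-benzyl-ent-catechin, via the Friedel–Crafts epoxy phenol 18 (not isolated)
Conditions: (PhO)2P(O)OH (10 mol %), 4 Å MS, CH2Cl2, −40 → 0 °C
Reagents that add atoms: none
Why: Proposed new method: diphenyl phosphate should ionise the carbinol of 17 first, because the 2,4,6-trioxygenated benzylic cation is far better stabilised than any epoxide-derived cation, and the ortho carbon of phenol 6 then attacks C4 to give 18, whose phenolic OH opens the protonated epoxide at its benzylic carbon; the closest known reaction types are the SN1 Friedel–Crafts benzylation of phenols with benzylic alcohols and the acid-catalysed 6-endo phenol–epoxide cyclisation used for flavan-3-ols, which have not been run as one domino on an epoxy carbinol. Ring C of the middle unit closes in the 6-endo-tet mode (O1 onto C2, with C4a–C4 already in place). C4 is set by the neighbouring epoxide carbon: allylic 1,3-strain with the two ortho oxygens of the ent-catechin ring holds the C3–H in the plane of the cation, and the arene should enter on the face that carries the epoxide oxygen (anti to the bulkier C3–C2 bond, guided by an ArOH···O hydrogen bond), which gives the 4β (3,4-cis) aryl group. C2 is set by inversion at the (S)-epoxide carbon, which gives 2R and the 2,3-trans relation, and C3 is carried over from step 7. The step needs arylation through the carbon ortho to the free OH of 6 in preference to its para carbon and to C8 of the top unit, secured by hydrogen-bond activation of the free phenol by the phosphate and by the fact that only the ortho adduct can cyclise, and it needs C4 ionisation before epoxide opening, secured by the electron-rich ent-catechin ring.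

Step 13
Reactants: 19 3-O-acetyl-penta-O-benzylgallocatechin-(4α→8)-5,7,3',4'-tetra-O-benzylcatechin-(4β→8)-penta-O-benzyl-ent-catechin
Product: 20 penta-O-benzylgallocatechin-(4α→8)-5,7,3',4'-tetra-O-benzylcatechin-(4β→8)-penta-O-benzyl-ent-catechin
Conditions: NaOMe (cat.), MeOH–THF, rt
Reagents that add atoms: none
Why: Zemplén transesterification removes the acetate and leaves the benzyl ethers and all stereocentres untouched.

Step 14
Reactants: 20 penta-O-benzylgallocatechin-(4α→8)-5,7,3',4'-tetra-O-benzylcatechin-(4β→8)-penta-O-benzyl-ent-catechin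
Product: 21 gallocatechin-(4α→8)-catechin-(4β→8)-ent-catechin (target)
Conditions: H2 (1 atm), Pd(OH)2/C, THF–MeOH–H2O, rt
Reagents that add atoms: none
Why: heterogeneous hydrogenolysis should cleave all fourteen benzyl ethers while the diaryl-substituted C4 centres and the pyran rings survive these neutral conditions.

Compound list
1 | (+)-gallocatechin, (2R,3S)-2-(3,4,5-trihydroxyphenyl)chromane-3,5,7-triol | Oc1cc(O)c2c(c1)O[C@H](c1cc(O)c(O)c(O)c1)[C@@H](O)C2 | starting material
2 | 5,7,3',4',5'-penta-O-benzyl-(+)-gallocatechin | O(Cc9ccccc9)c1cc(OCc9ccccc9)c2c(c1)O[C@H](c1cc(OCc9ccccc9)c(OCc9ccccc9)c(OCc9ccccc9)c1)[C@@H](O)C2 | intermediate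
3 | 4β-(2-ethoxyethoxy)-5,7,3',4',5'-penta-O-benzyl-(+)-gallocatechin | O(Cc9ccccc9)c1cc(OCc9ccccc9)c2c(c1)O[C@H](c1cc(OCc9ccccc9)c(OCc9ccccc9)c(OCc9ccccc9)c1)[C@@H](O)[C@H]2OCCOCC | intermediate
4 | 3-O-acetyl-4β-(2-ethoxyethoxy)-5,7,3',4',5'-penta-O-benzyl-(+)-gallocatechin | O(Cc9ccccc9)c1cc(OCc9ccccc9)c2c(c1)O[C@H](c1cc(OCc9ccccc9)c(OCc9ccccc9)c(OCc9ccccc9)c1)[C@@H](OC(C)=O)[C@H]2OCCOCC | intermediate
5 | 3,5-bis(benzyloxy)phenol | Oc1cc(OCc9ccccc9)cc(OCc9ccccc9)c1 | starting material
6 | 3-O-acetyl-4α-[2,4-bis(benzyloxy)-6-hydroxyphenyl]-5,7,3',4',5'-penta-O-benzyl-(+)-gallocatechin | O(Cc9ccccc9)c1cc(OCc9ccccc9)c2c(c1)O[C@H](c1cc(OCc9ccccc9)c(OCc9ccccc9)c(OCc9ccccc9)c1)[C@@H](OC(C)=O)[C@@H]2c1c(O)cc(OCc9ccccc9)cc1OCc9ccccc9 | intermediate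
7 | 3,4-bis(benzyloxy)benzaldehyde | O=Cc1ccc(OCc9ccccc9)c(OCc9ccccc9)c1 | starting material
8 | triethyl phosphonoacetate | CCOC(=O)CP(=O)(OCC)OCC | starting material
9 | ethyl (E)-3-[3,4-bis(benzyloxy)phenyl]prop-2-enoate | CCOC(=O)/C=C/c1ccc(OCc9ccccc9)c(OCc9ccccc9)c1 | intermediate
10 | (E)-3-[3,4-bis(benzyloxy)phenyl]prop-2-en-1-ol | OC/C=C/c1ccc(OCc9ccccc9)c(OCc9ccccc9)c1 | intermediate
11 | [(2S,3S)-3-[3,4-bis(benzyloxy)phenyl]oxiran-2-yl]methanol | OC[C@@H]1O[C@H]1c1ccc(OCc9ccccc9)c(OCc9ccccc9)c1 | intermediate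
12 | (2R,3S)-3-[3,4-bis(benzyloxy)phenyl]oxirane-2-carbaldehyde | O=C[C@@H]1O[C@H]1c1ccc(OCc9ccccc9)c(OCc9ccccc9)c1 | intermediate
13 | (−)-catechin (ent-catechin), (2S,3R)-2-(3,4-dihydroxyphenyl)chromane-3,5,7-triol | Oc1cc(O)c2c(c1)O[C@@H](c1ccc(O)c(O)c1)[C@H](O)C2 | starting material
14 | 3,5,7,3',4'-penta-O-benzyl-(−)-catechin | O(Cc9ccccc9)c1cc(OCc9ccccc9)c2c(c1)O[C@@H](c1ccc(OCc9ccccc9)c(OCc9ccccc9)c1)[C@H](OCc9ccccc9)C2 | intermediate
15 | 8-bromo-3,5,7,3',4'-penta-O-benzyl-(−)-catechin | Brc1c(OCc9ccccc9)cc(OCc9ccccc9)c2c1O[C@@H](c1ccc(OCc9ccccc9)c(OCc9ccccc9)c1)[C@H](OCc9ccccc9)C2 | intermediate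
16 | 8-lithio-3,5,7,3',4'-penta-O-benzyl-(−)-catechin | [Li]c1c(OCc9ccccc9)cc(OCc9ccccc9)c2c1O[C@@H](c1ccc(OCc9ccccc9)c(OCc9ccccc9)c1)[C@H](OCc9ccccc9)C2 | intermediate
17 | (RS)-[3,5,7,3',4'-penta-O-benzyl-(−)-catechin-8-yl]{(2S,3S)-3-[3,4-bis(benzyloxy)phenyl]oxiran-2-yl}methanol, both carbinol epimers | OC(c1c(OCc9ccccc9)cc(OCc9ccccc9)c2c1O[C@@H](c1ccc(OCc9ccccc9)c(OCc9ccccc9)c1)[C@H](OCc9ccccc9)C2)[C@@H]1O[C@H]1c1ccc(OCc9ccccc9)c(OCc9ccccc9)c1 | intermediate
18 | Friedel–Crafts adduct: 6 bonded through the carbon ortho to its phenolic OH to the former carbinol carbon of 17 (future C4, configured as in 19), (2S,3S)-epoxide intact | O(Cc9ccccc9)c1cc(OCc9ccccc9)c2c(c1)O[C@H](c1cc(OCc9ccccc9)c(OCc9ccccc9)c(OCc9ccccc9)c1)[C@@H](OC(C)=O)[C@@H]2c4c(O)c([C@H](c1c(OCc9ccccc9)cc(OCc9ccccc9)c2c1O[C@@H](c1ccc(OCc9ccccc9)c(OCc9ccccc9)c1)[C@H](OCc9ccccc9)C2)[C@@H]5O[C@H]5c1ccc(OCc9ccccc9)c(OCc9ccccc9)c1)c(OCc9ccccc9)cc4OCc9ccccc9 | intermediate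
19 | 3-O-acetyl-penta-O-benzylgallocatechin-(4α→8)-5,7,3',4'-tetra-O-benzylcatechin-(4β→8)-penta-O-benzyl-ent-catechin (middle unit 3-OH free) | O(Cc9ccccc9)c1cc(OCc9ccccc9)c2c(c1)O[C@H](c1cc(OCc9ccccc9)c(OCc9ccccc9)c(OCc9ccccc9)c1)[C@@H](OC(C)=O)[C@@H]2c1c(OCc9ccccc9)cc(OCc9ccccc9)c2c1O[C@H](c1ccc(OCc9ccccc9)c(OCc9ccccc9)c1)[C@@H](O)[C@H]2c1c(OCc9ccccc9)cc(OCc9ccccc9)c2c1O[C@@H](c1ccc(OCc9ccccc9)c(OCc9ccccc9)c1)[C@H](OCc9ccccc9)C2 | intermediate
20 | penta-O-benzylgallocatechin-(4α→8)-5,7,3',4'-tetra-O-benzylcatechin-(4β→8)-penta-O-benzyl-ent-catechin (top and middle 3-OH free) | O(Cc9ccccc9)c1cc(OCc9ccccc9)c2c(c1)O[C@H](c1cc(OCc9ccccc9)c(OCc9ccccc9)c(OCc9ccccc9)c1)[C@@H](O)[C@@H]2c1c(OCc9ccccc9)cc(OCc9ccccc9)c2c1O[C@H](c1ccc(OCc9ccccc9)c(OCc9ccccc9)c1)[C@@H](O)[C@H]2c1c(OCc9ccccc9)cc(OCc9ccccc9)c2c1O[C@@H](c1ccc(OCc9ccccc9)c(OCc9ccccc9)c1)[C@H](OCc9ccccc9)C2 | intermediate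
21 | gallocatechin-(4α→8)-catechin-(4β→8)-ent-catechin, CNP0155646.2 | Oc1cc(O)c2c(c1)O[C@H](c1cc(O)c(O)c(O)c1)[C@@H](O)[C@@H]2c1c(O)cc(O)c2c1O[C@H](c1ccc(O)c(O)c1)[C@@H](O)[C@H]2c1c(O)cc(O)c2c1O[C@@H](c1ccc(O)c(O)c1)[C@H](O)C2 | target

Total step count: 14. Longest linear sequence: 8 steps (steps 5, 6, 7, 8, 11, 12, 13, 14).

Steps most likely to fail

Step 12 (proposed new method). The phenol may arylate the C4 cation on the face anti to the epoxide oxygen (4α epimer), may react through its para carbon or through C8 of the top unit, or the electron-rich epoxide may isomerise before ring closure.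

Step 7. The acid-sensitive, electron-rich aryl epoxide may be opened by titanium alkoxide or tartrate during the epoxidation, with loss of material and of enantiomeric purity. The fallback replaces the titanium tartrate system by metal-free iminium catalysis; it sets out from 10 and comes back at 12, bypassing 11 and step 8. MnO2 oxidation gives (E)-3-[3,4-bis(benzyloxy)phenyl]prop-2-enal F1. Epoxidation with aqueous H2O2, catalysed by (R)-2-[bis(3,5-bis(trifluoromethyl)phenyl)(trimethylsilyloxy)methyl]pyrrolidine (the enantiomer selected on the steric-shielding model for the 2R,3S epoxide), should give 12 directly under near-neutral conditions.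

Step 4. The Friedel–Crafts coupling may show poor regioselectivity, with attack through the carbon para to the phenolic hydroxyl or double arylation. The fallback separates O-arylation from an O→C rearrangement, in the manner of aryl C-glycoside synthesis; it sets out from 4 and 5 and comes back at 6. At −78 °C with BF3·OEt2 and a short reaction time the phenol should be captured on oxygen to give 3-O-acetyl-4α-[3,5-bis(benzyloxy)phenoxy]-5,7,3',4',5'-penta-O-benzyl-(+)-gallocatechin F2. The isolated ether is then rearranged with Sc(OTf)3 (−30 → 0 °C): the flavanyl cation should be returned within the ion pair to the carbon ortho to the oxygen it left, again under acetoxonium control of the α face.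

Further compounds
F1 | step 7 | (E)-3-[3,4-bis(benzyloxy)phenyl]prop-2-enal | O=C/C=C/c1ccc(OCc9ccccc9)c(OCc9ccccc9)c1
F2 | step 4 | 3-O-acetyl-4α-[3,5-bis(benzyloxy)phenoxy]-5,7,3',4',5'-penta-O-benzyl-(+)-gallocatechin | O(Cc9ccccc9)c1cc(OCc9ccccc9)c2c(c1)O[C@H](c1cc(OCc9ccccc9)c(OCc9ccccc9)c(OCc9ccccc9)c1)[C@@H](OC(C)=O)[C@@H]2Oc1cc(OCc9ccccc9)cc(OCc9ccccc9)c1
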